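**Plan**

- The retrosynthesis cuts four bonds: O1–C8a and C4–C4a of the 7-hydroxychromanone, and O1''–C8a'' and C4''–C4a'' of the 5,7-dihydroxychromanone.
- Enabling feature: in each pyranone the benzo ring is held through two adjacent carbons, by the ring oxygen O1 and by the C4 carbonyl carbon. Each arene can therefore arrive as an aryne placed between the oxygen and the acyl carbon of a β-hydroxy carbonyl unit. What is left (C2–C3–C3''–C2'' with two oxygens and two acyl carbons) is the 8–8 dilactone of p-coumaric acid.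
- Forward: two molecules of p-coumaric acid are joined oxidatively to the 3,7-dioxabicyclo[3.3.0]octane-4,8-dione, which is benzylated and resolved; one lactone is opened to an N-methoxy-N-methylamide and the freed hydroxyl is silylated. Two o-silylaryl triflates are made separately.
- In one flask a chloro-substituted aryne builds the first pyranone on the lactone carbonyl; the alkoxide this releases builds the second pyranone with 3,5-bis(benzyloxy)benzyne on the amide. Epimerisation at C3/C3'' and hydrogenolysis (benzyl ethers and the C5 chlorine) finish the synthesis.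
- Stereochemistry: C2 and C2'' (both S) are the carbinol carbons of the resolved dilactone and their C–O bonds are never broken. C3 and C3'' emerge cis from the cis-fused dilactone and are equilibrated to the trans,trans (3R,3''R) arrangement.

Key step: step 11

Remark on the chemistry: the target is read as the 2,3-trans/2'',3''-trans (2S,3R,2''S,3''R) isomer; 4-(benzyloxy)phenol and 3,5-bis(benzyloxy)phenol are taken as purchasable; racemates 2 and 3 are drawn as their (1S,2S,5S,6S) enantiomer.

**Route**

Step 1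
Reactants: 1 p-coumaric acid; 1 p-coumaric acid
Product: 2 rac-(1S,2S,5S,6S)-2,6-bis(4-hydroxyphenyl)-3,7-dioxabicyclo[3.3.0]octane-4,8-dione
Conditions: FeCl3·6H2O (1.1 equiv per molecule of 1), acetone–H2O, rt
Reagents that add atoms: none
Why: Oxidative phenol coupling that joins two molecules of 1: one-electron oxidation of each gives a phenoxyl radical, 8–8 coupling of the two radicals gives a bis(quinone methide), and each carboxylic acid adds to the quinone methide carbon of the other half, which should give the cis-fused dilactone with both aryl groups on the convex face (racemic), as in the ferulic and sinapic acid series, a modest return being accepted at this first step.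

Step 2
Reactants: 2 rac-(1S,2S,5S,6S)-2,6-bis(4-hydroxyphenyl)-3,7-dioxabicyclo[3.3.0]octane-4,8-dione
Product: 3 rac-(1S,2S,5S,6S)-2,6-bis[4-(benzyloxy)phenyl]-3,7-dioxabicyclo[3.3.0]octane-4,8-dione
Conditions: BnBr (2.4 equiv), K2CO3, acetone, rt
Reagents that add atoms: benzyl bromide, BrCc1ccccc1
Why: Williamson ether synthesis on both phenols under mild carbonate conditions that should leave the two γ-lactones closed.

Step 3
Reactants: 3 rac-(1S,2S,5S,6S)-2,6-bis[4-(benzyloxy)phenyl]-3,7-dioxabicyclo[3.3.0]octane-4,8-dione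
Product: 4 (1S,2S,5S,6S)-2,6-bis[4-(benzyloxy)phenyl]-3,7-dioxabicyclo[3.3.0]octane-4,8-dione
Conditions: preparative SFC, amylose tris(3,5-dimethylphenylcarbamate) phase, CO2–MeOH
Reagents that add atoms: none
Why: Resolution of a racemate by chromatography on a chiral stationary phase; the rigid C2-symmetric dilactone should separate well, and the (1S,2S,5S,6S) enantiomer, whose C2 and C6 become C2 and C2'' of the target, is carried on.

Step 4
Reactants: 4 (1S,2S,5S,6S)-2,6-bis[4-(benzyloxy)phenyl]-3,7-dioxabicyclo[3.3.0]octane-4,8-dione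
Product: 5 (2S,3S,4S)-2-[4-(benzyloxy)phenyl]-4-{(S)-[4-(benzyloxy)phenyl](hydroxy)methyl}-N-methoxy-N-methyl-5-oxooxolane-3-carboxamide
Conditions: MeNH(OMe)·HCl (1.05 equiv), i-PrMgCl (2.1 equiv), THF, −20 °C; aq. NH4Cl
Reagents that add atoms: N,O-dimethylhydroxylamine hydrochloride, CNOC.Cl
Why: Lactone aminolysis with the chloromagnesium amide of N,O-dimethylhydroxylamine; the two lactones are homotopic, so one equivalent should give a single mono-amide with all four stereocentres untouched, unreacted 4 being recycled.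

Step 5
Reactants: 5 (2S,3S,4S)-2-[4-(benzyloxy)phenyl]-4-{(S)-[4-(benzyloxy)phenyl](hydroxy)methyl}-N-methoxy-N-methyl-5-oxooxolane-3-carboxamide
Product: 6 (2S,3S,4S)-2-[4-(benzyloxy)phenyl]-4-{(S)-[4-(benzyloxy)phenyl][(trimethylsilyl)oxy]methyl}-N-methoxy-N-methyl-5-oxooxolane-3-carboxamide
Conditions: TMSCl, imidazole, CH2Cl2, 0 °C
Reagents that add atoms: chlorotrimethylsilane, C[Si](C)(C)Cl
Why: Standard O-silylation of a secondary alcohol, which stops the γ-hydroxy amide from relactonising and lets fluoride later release the alkoxide without a proton on oxygen.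

Step 6
Reactants: 7 4-(benzyloxy)phenol
Product: 8 4-(benzyloxy)-2-chlorophenol
Conditions: SO2Cl2 (1.05 equiv), i-Bu2NH (cat.), toluene, 0 °C to rt
Reagents that add atoms: sulfuryl chloride, O=S(=O)(Cl)Cl
Why: Electrophilic aromatic chlorination; the free hydroxyl is the strongest director and its para position is blocked, so chlorine should enter ortho to OH.

Step 7
Reactants: 8 4-(benzyloxy)-2-chlorophenol
Product: 9 4-(benzyloxy)-2-bromo-6-chlorophenol
Conditions: NBS, MeCN, 0 °C
Reagents that add atoms: N-bromosuccinimide, O=C1CCC(=O)N1Br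
Why: Electrophilic aromatic bromination at the one remaining position ortho to the hydroxyl group.

Step 8
Reactants: 9 4-(benzyloxy)-2-bromo-6-chlorophenol
Product: 12 4-(benzyloxy)-2-chloro-6-(trimethylsilyl)phenyl trifluoromethanesulfonate, via aryl silyl ether 10 (not isolated), via lithium silylphenoxide 11 (not isolated)
Conditions: HMDS, THF, 65 °C, evaporate; n-BuLi, THF, −100 °C; Tf2O, −100 to −78 °C
Reagents that add atoms: hexamethyldisilazane, C[Si](C)(C)N[Si](C)(C)C; trifluoromethanesulfonic anhydride, O=S(=O)(OS(=O)(=O)C(F)(F)F)C(F)(F)F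
Why: O-silylation, bromine–lithium exchange, 1,3 O-to-C silyl shift (retro-Brook rearrangement) and O-triflation of the phenoxide, the standard way to o-silylaryl triflates; exchange at −100 °C should be faster than any attack on the benzyl ether or the aryl chloride.

Step 9
Reactants: 13 3,5-bis(benzyloxy)phenol
Product: 14 3,5-bis(benzyloxy)-2-bromophenol
Conditions: NBS, CH2Cl2, −78 to 0 °C
Reagents that add atoms: N-bromosuccinimide, O=C1CCC(=O)N1Br
Why: Electrophilic aromatic bromination ortho to the free hydroxyl at low temperature, the two equivalent ortho positions being less hindered than the position between the benzyloxy groups.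

Step 10
Reactants: 14 3,5-bis(benzyloxy)-2-bromophenol
Product: 17 3,5-bis(benzyloxy)-2-(trimethylsilyl)phenyl trifluoromethanesulfonate, via aryl silyl ether 15 (not isolated), via lithium silylphenoxide 16 (not isolated)
Conditions: HMDS, THF, 65 °C, evaporate; n-BuLi, THF, −100 °C; Tf2O, −100 to −78 °C
Reagents that add atoms: hexamethyldisilazane, C[Si](C)(C)N[Si](C)(C)C; trifluoromethanesulfonic anhydride, O=S(=O)(OS(=O)(=O)C(F)(F)F)C(F)(F)F
Why: The same O-silylation, bromine–lithium exchange, retro-Brook rearrangement and O-triflation sequence as in step 8, here on a phenol without a halogen spectator.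

Step 11
Reactants: 6 (2S,3S,4S)-2-[4-(benzyloxy)phenyl]-4-{(S)-[4-(benzyloxy)phenyl][(trimethylsilyl)oxy]methyl}-N-methoxy-N-methyl-5-oxooxolane-3-carboxamide; 12 4-(benzyloxy)-2-chloro-6-(trimethylsilyl)phenyl trifluoromethanesulfonate; 17 3,5-bis(benzyloxy)-2-(trimethylsilyl)phenyl trifluoromethanesulfonate
Product: 22 (2S,3S)-7-(benzyloxy)-3-{(2S,3S)-5,7-bis(benzyloxy)-2-[4-(benzyloxy)phenyl]-4-oxochroman-3-yl}-2-[4-(benzyloxy)phenyl]-5-chlorochroman-4-one, via cesium alkoxide 18 (not isolated), via chloroaryne 19 (not isolated), via chromanone alkoxide 20 (not isolated), via dibenzyloxyaryne 21 (not isolated)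
Conditions: CsF (6 equiv), 18-crown-6, THF, 0 °C to rt, 6 and 12 (1.2 equiv) added together; then 17 (1.4 equiv), rt; aq. NH4Cl
Reagents that add atoms: none
Why: Proposed new method: fluoride removes the O-silyl group of 6 to give alkoxide 18 and converts 12 into aryne 19; 18 adds to the aryne carbon remote from chlorine, and the aryl anion so formed attacks the lactone carbonyl in a 6-exo-trig acyl substitution that closes the 5-chloro pyranone (O1–C8a and C4–C4a) and sets the lactone oxygen free as alkoxide 20 (in equilibrium with its lactolate), after which 20 adds to aryne 21 from 17 and the new aryl anion closes the second pyranone (O1''–C8a'' and C4''–C4a'') on the N-methoxy-N-methylamide, again 6-exo-trig. The closest known reaction type is the fluoride-mediated annulation of arynes with salicylate esters to xanthones, in which an oxygen nucleophile adds to the aryne and the aryl anion is trapped by the neighbouring acyl group; here an aliphatic β-oxido lactone and a β-oxido amide take the place of the salicylate and the first annulation triggers the second. No stereocentre is made: C2 and C2'' keep the S configuration of 4 because only O–aryl bonds form at their oxygens, and C3 and C3'' keep the cis relationship to their aryl neighbours that the cis-fused dilactone imposes. Regioselectivity at each aryne should follow from the inductively withdrawing chloro or benzyloxy group next to one aryne carbon, which directs the alkoxide to the far carbon and leaves the anion beside the substituent, that is at the future C4a. The order of addition decides which arene is built onto which half, and since the carbon core is C2-symmetric both orders give the same product, so the chloroaryl anion, which could otherwise lose chloride, is matched with the more electrophilic lactone and the more robust dialkoxyaryl anion with the amide. The step needs acyl capture to outrun retro-aldol cleavage of the β-oxido carbonyl units and protonation of the aryl anions, which the aprotic medium, the release of the alkoxide only in the presence of the aryne precursor and the six-membered geometry of both captures are meant to secure.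

Step 12
Reactants: 22 (2S,3S)-7-(benzyloxy)-3-{(2S,3S)-5,7-bis(benzyloxy)-2-[4-(benzyloxy)phenyl]-4-oxochroman-3-yl}-2-[4-(benzyloxy)phenyl]-5-chlorochroman-4-one
Product: 23 (2S,3R)-7-(benzyloxy)-3-{(2S,3R)-5,7-bis(benzyloxy)-2-[4-(benzyloxy)phenyl]-4-oxochroman-3-yl}-2-[4-(benzyloxy)phenyl]-5-chlorochroman-4-one
Conditions: DBU (0.3 equiv), THF–MeOH, rt
Reagents that add atoms: none
Why: Base-mediated epimerisation through the ketone enolates under thermodynamic control: each 2,3-cis chromanone should relax to the 2,3-trans isomer with the C2 aryl group and the C3 substituent both equatorial, while methanol reprotonates the enolate faster than it can expel the ring oxygen, so that C2 and C2'' stay S.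

Step 13
Reactants: 23 (2S,3R)-7-(benzyloxy)-3-{(2S,3R)-5,7-bis(benzyloxy)-2-[4-(benzyloxy)phenyl]-4-oxochroman-3-yl}-2-[4-(benzyloxy)phenyl]-5-chlorochroman-4-one
Product: 24 (2S,3R)-3-[(2S,3R)-5,7-dihydroxy-2-(4-hydroxyphenyl)-4-oxochroman-3-yl]-7-hydroxy-2-(4-hydroxyphenyl)chroman-4-one
Conditions: H2 (1 atm), 10% Pd/C, NaOAc (1.5 equiv), EtOAc–MeOH, rt
Reagents that add atoms: none
Why: Catalytic hydrogenolysis of the five benzyl ethers together with hydrodechlorination of the aryl chloride over Pd/C, NaOAc taking up the HCl so that the medium stays too weakly basic to open the flavanone rings.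

**Compound list**

1 | p-coumaric acid, (E)-3-(4-hydroxyphenyl)prop-2-enoic acid | O=C(O)/C=C/c1ccc(O)cc1 | starting material
2 | rac-(1S,2S,5S,6S)-2,6-bis(4-hydroxyphenyl)-3,7-dioxabicyclo[3.3.0]octane-4,8-dione (racemate, one enantiomer drawn) | O=C2[C@@H]1[C@@H](c3ccc(O)cc3)OC(=O)[C@@H]1[C@H](O2)c1ccc(O)cc1 | intermediate
3 | rac-(1S,2S,5S,6S)-2,6-bis[4-(benzyloxy)phenyl]-3,7-dioxabicyclo[3.3.0]octane-4,8-dione (racemate, one enantiomer drawn) | O=C2[C@@H]1[C@@H](c3ccc(OCc4ccccc4)cc3)OC(=O)[C@@H]1[C@H](O2)c1ccc(OCc2ccccc2)cc1 | intermediate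
4 | (1S,2S,5S,6S)-2,6-bis[4-(benzyloxy)phenyl]-3,7-dioxabicyclo[3.3.0]octane-4,8-dione | O=C2[C@@H]1[C@@H](c3ccc(OCc4ccccc4)cc3)OC(=O)[C@@H]1[C@H](O2)c1ccc(OCc2ccccc2)cc1 | intermediate
5 | (2S,3S,4S)-2-[4-(benzyloxy)phenyl]-4-{(S)-[4-(benzyloxy)phenyl](hydroxy)methyl}-N-methoxy-N-methyl-5-oxooxolane-3-carboxamide | CON(C)C(=O)[C@@H]1[C@@H](c2ccc(OCc3ccccc3)cc2)OC(=O)[C@@H]1[C@H](O)c1ccc(OCc2ccccc2)cc1 | intermediate
6 | (2S,3S,4S)-2-[4-(benzyloxy)phenyl]-4-{(S)-[4-(benzyloxy)phenyl][(trimethylsilyl)oxy]methyl}-N-methoxy-N-methyl-5-oxooxolane-3-carboxamide | CON(C)C(=O)[C@@H]1[C@@H](c2ccc(OCc3ccccc3)cc2)OC(=O)[C@@H]1[C@H](O[Si](C)(C)C)c1ccc(OCc2ccccc2)cc1 | intermediate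
7 | 4-(benzyloxy)phenol | Oc1ccc(OCc2ccccc2)cc1 | starting material
8 | 4-(benzyloxy)-2-chlorophenol | Oc1ccc(OCc2ccccc2)cc1Cl | intermediate
9 | 4-(benzyloxy)-2-bromo-6-chlorophenol | Oc1c(Cl)cc(OCc2ccccc2)cc1Br | intermediate
10 | [4-(benzyloxy)-2-bromo-6-chlorophenoxy]trimethylsilane | C[Si](C)(C)Oc1c(Cl)cc(OCc2ccccc2)cc1Br | intermediate
11 | lithium 4-(benzyloxy)-2-chloro-6-(trimethylsilyl)phenoxide | [Li+].[O-]c1c(Cl)cc(OCc2ccccc2)cc1[Si](C)(C)C | intermediate
12 | 4-(benzyloxy)-2-chloro-6-(trimethylsilyl)phenyl trifluoromethanesulfonate | C[Si](C)(C)c1cc(OCc2ccccc2)cc(Cl)c1OS(=O)(=O)C(F)(F)F | intermediate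
13 | 3,5-bis(benzyloxy)phenol | Oc1cc(OCc2ccccc2)cc(OCc2ccccc2)c1 | starting material
14 | 3,5-bis(benzyloxy)-2-bromophenol | Oc1cc(OCc2ccccc2)cc(OCc2ccccc2)c1Br | intermediate
15 | [3,5-bis(benzyloxy)-2-bromophenoxy]trimethylsilane | C[Si](C)(C)Oc1cc(OCc2ccccc2)cc(OCc2ccccc2)c1Br | intermediate
16 | lithium 3,5-bis(benzyloxy)-2-(trimethylsilyl)phenoxide | [Li+].[O-]c1cc(OCc2ccccc2)cc(OCc2ccccc2)c1[Si](C)(C)C | intermediate
17 | 3,5-bis(benzyloxy)-2-(trimethylsilyl)phenyl trifluoromethanesulfonate | C[Si](C)(C)c1c(OCc2ccccc2)cc(OCc2ccccc2)cc1OS(=O)(=O)C(F)(F)F | intermediate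
18 | cesium (S)-[4-(benzyloxy)phenyl]{(2S,3S,4S)-2-[4-(benzyloxy)phenyl]-3-[methoxy(methyl)carbamoyl]-5-oxooxolan-4-yl}methanolate | [Cs+].CON(C)C(=O)[C@@H]1[C@@H](c2ccc(OCc3ccccc3)cc2)OC(=O)[C@@H]1[C@H]([O-])c1ccc(OCc2ccccc2)cc1 | intermediate
19 | 5-(benzyloxy)-3-chlorobenzyne | ClC1=CC(OCc2ccccc2)=CC#C1 | intermediate
20 | cesium (1S,2S)-1-[4-(benzyloxy)phenyl]-2-{(2S,3S)-7-(benzyloxy)-2-[4-(benzyloxy)phenyl]-5-chloro-4-oxochroman-3-yl}-3-[methoxy(methyl)amino]-3-oxopropan-1-olate | [Cs+].CON(C)C(=O)[C@H]([C@H]([O-])c1ccc(OCc2ccccc2)cc1)[C@@H]1C(=O)c2c(Cl)cc(OCc3ccccc3)cc2O[C@@H]1c1ccc(OCc2ccccc2)cc1 | intermediate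
21 | 3,5-bis(benzyloxy)benzyne | C1#CC(OCc2ccccc2)=CC(OCc2ccccc2)=C1 | intermediate
22 | (2S,3S)-7-(benzyloxy)-3-{(2S,3S)-5,7-bis(benzyloxy)-2-[4-(benzyloxy)phenyl]-4-oxochroman-3-yl}-2-[4-(benzyloxy)phenyl]-5-chlorochroman-4-one (cis,cis) | O=C1c2c(Cl)cc(OCc3ccccc3)cc2O[C@H](c2ccc(OCc3ccccc3)cc2)[C@@H]1[C@@H]1C(=O)c2c(OCc3ccccc3)cc(OCc3ccccc3)cc2O[C@@H]1c1ccc(OCc2ccccc2)cc1 | intermediate
23 | (2S,3R)-7-(benzyloxy)-3-{(2S,3R)-5,7-bis(benzyloxy)-2-[4-(benzyloxy)phenyl]-4-oxochroman-3-yl}-2-[4-(benzyloxy)phenyl]-5-chlorochroman-4-one (trans,trans) | O=C1c2c(Cl)cc(OCc3ccccc3)cc2O[C@H](c2ccc(OCc3ccccc3)cc2)[C@H]1[C@H]1C(=O)c2c(OCc3ccccc3)cc(OCc3ccccc3)cc2O[C@@H]1c1ccc(OCc2ccccc2)cc1 | intermediate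
24 | (2S,3R)-3-[(2S,3R)-5,7-dihydroxy-2-(4-hydroxyphenyl)-4-oxochroman-3-yl]-7-hydroxy-2-(4-hydroxyphenyl)chroman-4-one | O=C1c2ccc(O)cc2O[C@H](c2ccc(O)cc2)[C@H]1[C@H]1C(=O)c2c(O)cc(O)cc2O[C@@H]1c1ccc(O)cc1 | target

**Step count**

Total: 13 steps. Longest linear sequence: 8 steps (1, 2, 3, 4, 5, 11, 12, 13).

**Steps most likely to fail**

Step 11 (proposed new method). Several processes can divert it:
- retro-aldol fragmentation of the β-oxido lactone or amide before O-arylation;
- proton transfer to an aryl anion, for instance from the acidic C3 position of the first chromanone, in place of acyl attack;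
- loss of chloride from the chloroaryl anion;
- the first adduct resting as its lactolate instead of reopening.

The fallback uses known chemistry with the bond order reversed: aryllithium addition to the lactones first, ring closure by intramolecular SNAr second. It sets out from 4 and returns at 22.
- O-Benzylation of 5-fluororesorcinol gives 1,3-bis(benzyloxy)-5-fluorobenzene F1, and NBS bromination para to one benzyloxy group gives 2-bromo-1,5-bis(benzyloxy)-3-fluorobenzene F2.
- Bromine–lithium exchange with n-BuLi at −78 °C gives 2,4-bis(benzyloxy)-6-fluorophenyllithium F3.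
- O-Benzylation of 3-chloro-5-fluorophenol gives 1-(benzyloxy)-3-chloro-5-fluorobenzene F4, which LDA at −78 °C deprotonates between the halogens to give 4-(benzyloxy)-2-chloro-6-fluorophenyllithium F5.
- Dilactone 4 in THF at −78 °C is treated with one equivalent of F3, which should stop at the mono-lactolate, and then with F5. Work-up with aq. NH4Cl gives (2S,3S)-1-[4-(benzyloxy)-2-chloro-6-fluorophenyl]-4-[2,4-bis(benzyloxy)-6-fluorophenyl]-2,3-bis{(S)-[4-(benzyloxy)phenyl](hydroxy)methyl}butane-1,4-dione F6, which may rest as its bis-lactol. Symmetric bis-adducts are removed by chromatography.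
- KHMDS in THF at −40 to 0 °C closes both pyranones by displacement of fluoride ortho to each ketone. The alkoxide oxygens are retained, so C2 and C2'' keep their configuration and the product is 22.

Step 12. The equilibration may stop short of the trans,trans isomer, or the enolate may eject the ring oxygen by β-elimination and re-close, which would erode the configuration at C2 and C2''. The fallback moves the equilibration to the last stage and runs it without an enolate; it sets out from 22 and returns at 24. Compound 22 is hydrogenolysed first (H2, Pd/C, NaOAc, EtOAc–MeOH) to (2S,3S)-3-[(2S,3S)-5,7-dihydroxy-2-(4-hydroxyphenyl)-4-oxochroman-3-yl]-7-hydroxy-2-(4-hydroxyphenyl)chroman-4-one F7. C3 and C3'' are then equilibrated through the neutral enols with dilute HCl in MeOH at 50 °C to give 24.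

Step 1. Radical coupling of the unsubstituted phenol may take other courses (8–5 or 8–O–4 coupling, oligomerisation), or oxidation may be too slow, so that little dilactone forms. The fallback changes the species that is oxidised; it sets out from 1 and returns at 3. Compound 1 is O-benzylated (BnBr, KOH, EtOH–H2O, reflux) to (E)-3-[4-(benzyloxy)phenyl]prop-2-enoic acid F8. Two molecules of F8 are then joined through the arene radical cation with CoF3 in TFA–CH2Cl2 at 0 °C, a one-electron oxidative dimerisation of 4-alkoxycinnamic acids that leads directly to the benzylated dilactone 3.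

**Further compounds**

F1 | step 11 | 1,3-bis(benzyloxy)-5-fluorobenzene | Fc1cc(OCc2ccccc2)cc(OCc2ccccc2)c1
F2 | step 11 | 2-bromo-1,5-bis(benzyloxy)-3-fluorobenzene | Fc1cc(OCc2ccccc2)cc(OCc2ccccc2)c1Br
F3 | step 11 | 2,4-bis(benzyloxy)-6-fluorophenyllithium | [Li]c1c(F)cc(OCc2ccccc2)cc1OCc1ccccc1
F4 | step 11 | 1-(benzyloxy)-3-chloro-5-fluorobenzene | Fc1cc(Cl)cc(OCc2ccccc2)c1
F5 | step 11 | 4-(benzyloxy)-2-chloro-6-fluorophenyllithium | [Li]c1c(F)cc(OCc2ccccc2)cc1Cl
F6 | step 11 | (2S,3S)-1-[4-(benzyloxy)-2-chloro-6-fluorophenyl]-4-[2,4-bis(benzyloxy)-6-fluorophenyl]-2,3-bis{(S)-[4-(benzyloxy)phenyl](hydroxy)methyl}butane-1,4-dione | O=C(c1c(Cl)cc(OCc2ccccc2)cc1F)[C@H]([C@H](O)c1ccc(OCc2ccccc2)cc1)[C@H](C(=O)c1c(OCc2ccccc2)cc(OCc2ccccc2)cc1F)[C@H](O)c1ccc(OCc2ccccc2)cc1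
F7 | step 12 | (2S,3S)-3-[(2S,3S)-5,7-dihydroxy-2-(4-hydroxyphenyl)-4-oxochroman-3-yl]-7-hydroxy-2-(4-hydroxyphenyl)chroman-4-one | O=C1c2ccc(O)cc2O[C@H](c2ccc(O)cc2)[C@@H]1[C@@H]1C(=O)c2c(O)cc(O)cc2O[C@@H]1c1ccc(O)cc1
F8 | step 1 | (E)-3-[4-(benzyloxy)phenyl]prop-2-enoic acid | O=C(O)/C=C/c1ccc(OCc2ccccc2)cc1
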